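**Abbreviations:** prenyl = 3-methylbut-2-en-1-yl; MOM = methoxymethyl; TIPS = triisopropylsilyl; Piv = pivaloyl (2,2-dimethylpropanoyl). Chroman numbering (O1, C2, C3, C4, C4a, C5–C8, C8a) is used throughout.

## The problem

Target 21 is a flavan: a dihydropyran (ring C) fused to a benzene ring (ring A) and carrying a 3,5-dimethoxyphenyl group (ring B) on C2. Ring A is a phloroglucinol unit in which only C8 is unsubstituted. The prenyl group at C6 lies between the phenols at C5 and C7 and para to the ring oxygen O1, so the 8-prenyl isomer is the regiochemical trap. C2 (R) is the only stereocentre and nothing else in the molecule can control it, so its configuration must come from a catalyst, a reagent or a resolved building block. Once set, C2 must be kept away from any carbanion at C3, which would expel the aryloxide O1 as in the flavanone–chalcone equilibrium. The prenyl olefin cyclises onto a flanking phenol under strong acid and is lost on hydrogenation. The free phloroglucinol ring is easily oxidised, and the two aryl methyl ethers rule out Lewis-acid dealkylation as a way to unmask the phenols. The enabling feature is C2 itself: it is benzylic and bound to O1, so in an open-chain ArCH2–O–aryl ether its C–H bond is a hydride donor. That hydrogen lies in a 1,5-relationship to an ortho benzylic carbon (the future C4), so hydride transfer followed by C2–C3 bond formation builds ring C and the stereocentre from an achiral ether.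

## Retrosynthesis

**21 back to 20 (two O–acyl bonds).** The phenols are released last from the bis-pivalate 20. The alternative of freeing them earlier would expose an oxidisable resorcinol and two acylable OH groups to the radical decarboxylation. Compound 20 has the full skeleton and the stereocentre; the forward reaction only has to cleave two hindered aryl esters without touching C2 or the prenyl group.

**20 back to 18 and 16 (the two C3–carboxyl bonds).** The two carboxyl groups on C3 are the price of the key step and are removed one at a time. The second goes by a radical decarboxylation of acid 18. The first goes by deallylation of the diallyl ester 16 to the malonic acid 17 and thermal loss of CO2. Allyl esters are preferred to methyl esters for two reasons. A halide-induced dealkoxycarbonylation of a methyl ester would generate a C3 ester enolate beside the aryloxy leaving group at C2. Saponification would also strip the pivalates before the radical step. The forward steps must leave C2 untouched; the configuration at C3 is irrelevant.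

**16 back to 14 (C2–C3 bond, with one hydrogen returned from C4 to C2).** This is the strategic cut. The neighbouring cuts each have a cost. Cutting O1–C2 or O1–C8a requires a stereocentre made beforehand in an open chain. Cutting C4–C4a leaves an unsaturated ring that must be reduced beside the prenyl group. The C2–C3 cut leads to 14, an achiral, acyclic benzylidene malonate in which the ether CH2 is the hydride donor and the alkylidene carbon the acceptor. The forward reaction must use only that CH2 as donor and must form C2–C3 with control of the face of the oxocarbenium ion.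

**14 back to 12 and 13 (the C4=C3 double bond).** A Knoevenagel condensation joins aldehyde 12 and diallyl malonate 13. It has to follow the acylation of the phenols, because a free ortho-phenol would lactonise onto the malonate to give a coumarin. The precursors are an aromatic aldehyde and a commercial diester; the forward reaction must tolerate a carbonyl group flanked by two ortho substituents.

**12 back to 11, 10, and 8 with 9 (two O–acyl bonds, then the O1–CH2 bond and two acetals).** Pivalates are required in the key step. An acetal at O5 would itself be a 1,5-hydride donor, and acyloxy groups keep ring A from deactivating the acceptor. MOM ethers are required earlier for the metalation. The exchange 10 to 11 to 12 is therefore placed after the ether bond to 3,5-dimethoxybenzyl bromide 9 is made at the single free phenol of salicylaldehyde 8. The forward steps need a mild acetal cleavage that spares the prenyl group.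

**8 back to 7 (the C4a–CHO bond).** Phenol 7 is symmetric, so its two ortho positions are identical. Ortho-formylation therefore fixes the ring A pattern, with O1 para to prenyl, without any selectivity question. Direct C-prenylation of a trihydroxybenzaldehyde would be shorter but leaves the three oxygens to be told apart afterwards.

**7 back to 6, 3 with 4, then 2 and 1 (the C6–prenyl bond and the oxygen protecting groups).** The prenyl group from 4 is placed by directed metalation between the two MOM ethers of 3. The third oxygen is marked by a bulky silyl group that does not direct lithiation and is removed to give 7. Compound 3 comes from phloroglucinol 1 through the bis-MOM ether 2. The forward reaction needs lithiation only at the doubly activated position.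

## Roads not taken

**Alternative 1:** The cut is O1–C8a, with ring A carried as a 5-silyloxycyclohexane-1,3-dione. The hydroxy dione A2 would cyclodehydrate, the benzylic alcohol adding to one carbonyl of the symmetric dione, to give the vinylogous ester A1. Prenylation at C6 through the kinetic enolate with 4, desilylation, oxidation at C7 and tautomerisation would then give the aromatic ring.
- Merits: the stereocentre comes from a well-established asymmetric ketone reduction and its C–O bond is never broken. The dione is symmetric, so ring closure has no regiochemical issue.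
- Weak points: the C6 enolate of A1 has the silyloxy group at C7 in the beta position, so elimination and loss of the C7 oxygen are likely. Attaching the side chain of A2 to C2 of a 1,3-dione competes with O-alkylation. The late oxidation and aromatisation must spare the prenyl group.
- Comparison: Alternative 1 is stronger in stereocontrol, because its asymmetric step is proven and the chosen plan's is not. The chosen plan sets against this an aromatic ring A from the first step, a substitution pattern fixed by symmetry, and no oxidation-level changes in the presence of the prenyl group.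

**Alternative 2:** The cut goes through ring A (C4a–C5 and C6–C7). The fused alkoxycyclobutenone A4 would open thermally to a vinylketene that combines with the siloxyalkyne A5 in a Danheiser benzannulation. This gives A3, which lacks only desilylation to reach 21.
- Merits: it is convergent. The prenyl group and both oxygens are placed in one regiodefined step, and no protecting-group exchange is needed.
- Weak points: neither partner is simple. A4 is a strained bicyclic cyclobutenone that must already carry the C2 stereocentre, so an asymmetric step and a ketene cycloaddition are still needed before the key step. A5 is a heat- and acid-sensitive skipped enyne ynol ether. The annulation needs prolonged heating and releases a free phenol beside the prenyl group.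
- Comparison: in convergence and in the end game Alternative 2 is better. In total step count and in the accessibility of its partners it is worse than the chosen plan, which draws on four commercial building blocks.

**Alternative 3:** The cut is C4–C4a. The enantioenriched aryl propargyl ether A7 would come from phenol 7 and the propargylic alcohol A8 by Mitsunobu inversion. Ph3PAuNTf2 (monovalent gold) would activate the alkyne for 6-endo-dig attack by the ortho carbon, giving the 2H-chromene A6. Reduction of C3=C4 and MOM removal would follow.
- Merits: it is the shortest road and shares 7 with the chosen route. The stereocentre comes from precedented asymmetric alkynylation or ynone reduction, and the symmetric ring makes both ortho carbons equivalent.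
- Weak points: the Mitsunobu step on a secondary benzylic propargylic alcohol risks SN2' attack and partial racemisation. The doubly activated C2–O bond of A7 can ionise under cationic gold. A6 can racemise by reversible oxa-6π ring opening. Gold must ignore the prenyl olefin and the acetals. The C3=C4 bond must then be reduced without touching the prenyl group or hydrogenolysing C2–O1.
- Comparison: Alternative 3 is clearly better in step economy and in the precedent for its asymmetric step. The chosen plan sets against it a stereocentre created directly in a saturated chroman that has no racemisation pathway, no chemoselective reduction, and no gold beside the prenyl olefin and the acetals. It pays for this with the three-step removal of the malonate carbons and an untested enantioselective step.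

Key step: step 10

**Remark on descriptors:** In 16 and 17 the C2 descriptor is S because C3, carrying two carboxyl carbons, outranks the aryl group. The spatial arrangement is that of (2R)-21, and the descriptor returns to R from 18 onward.

**Assumption:** The facial sense of induction of the Sc(OTf)3–pybox complex cannot be predicted with confidence. The ligand enantiomer that gives (2S)-16 is to be chosen by trial.

## Route

Step 1
Reactants: 1 phloroglucinol (benzene-1,3,5-triol)
Product: 2 3,5-bis(methoxymethoxy)phenol
Conditions: MOMCl (2.0 equiv), iPr2NEt, DMF, 0 °C → rt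
Reagents that add atoms: chloromethyl methyl ether (MOMCl), COCCl
Why: O-alkylation of the phenol with an alpha-chloro ether (Williamson type); the mono-, bis- and tris-ethers form statistically and should be separable. The symmetric bis-ether 2 keeps exactly one free phenol, the future O1.

Step 2
Reactants: 2 3,5-bis(methoxymethoxy)phenol
Product: 3 [3,5-bis(methoxymethoxy)phenoxy]triisopropylsilane
Conditions: TIPSCl, imidazole, DMF, rt
Reagents that add atoms: triisopropylsilyl chloride (TIPSCl), CC(C)[Si](Cl)(C(C)C)C(C)C
Why: Imidazole-promoted silylation of a phenol; the TIPS ether is stable to n-BuLi, shields its ortho positions and is a poor directing group.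

Step 3
Reactants: 3 [3,5-bis(methoxymethoxy)phenoxy]triisopropylsilane; 4 prenyl bromide (1-bromo-3-methylbut-2-ene)
Product: 6 [3,5-bis(methoxymethoxy)-4-prenylphenoxy]triisopropylsilane, via [2,6-bis(methoxymethoxy)-4-(triisopropylsilyloxy)phenyl]lithium 5 (not isolated)
Conditions: n-BuLi, THF, 0 °C; CuBr·SMe2 (10 mol %), then 4, −78 °C → rt
Reagents that add atoms: none
Why: Directed ortho-metalation at the position between the two cooperating MOM ethers, then copper-catalysed SN2 allylation of the aryllithium by prenyl bromide; the positions next to the bulky OTIPS group should not be lithiated.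

Step 4
Reactants: 6 [3,5-bis(methoxymethoxy)-4-prenylphenoxy]triisopropylsilane
Product: 7 3,5-bis(methoxymethoxy)-4-prenylphenol
Conditions: TBAF, THF, 0 °C
Reagents that add atoms: none
Why: Fluoride-induced cleavage of the aryl silyl ether; the MOM ethers and the prenyl group are inert to fluoride.

Step 5
Reactants: 7 3,5-bis(methoxymethoxy)-4-prenylphenol
Product: 8 2-hydroxy-4,6-bis(methoxymethoxy)-5-prenylbenzaldehyde
Conditions: MgCl2, Et3N, (CH2O)n, MeCN, reflux
Reagents that add atoms: paraformaldehyde (as formaldehyde), C=O
Why: Casnati–Skattebøl ortho-formylation: the magnesium phenoxide adds to formaldehyde at the ortho carbon and the benzylic alkoxide passes hydride to a second formaldehyde. The two ortho positions of 7 are identical, so only one aldehyde can form and O1 ends para to the prenyl group.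

Step 6
Reactants: 8 2-hydroxy-4,6-bis(methoxymethoxy)-5-prenylbenzaldehyde; 9 3,5-dimethoxybenzyl bromide
Product: 10 2-[(3,5-dimethoxybenzyl)oxy]-4,6-bis(methoxymethoxy)-5-prenylbenzaldehyde
Conditions: K2CO3, DMF, rt → 50 °C
Reagents that add atoms: none
Why: Williamson ether synthesis on the only free phenol with a reactive benzylic bromide.

Step 7
Reactants: 10 2-[(3,5-dimethoxybenzyl)oxy]-4,6-bis(methoxymethoxy)-5-prenylbenzaldehyde
Product: 11 2-[(3,5-dimethoxybenzyl)oxy]-4,6-dihydroxy-5-prenylbenzaldehyde
Conditions: HCl (about 1 M) in MeOH, 0 °C → rt; aqueous work-up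
Reagents that add atoms: none
Why: Acid-catalysed acetal exchange with methanol removes both MOM groups as dimethoxymethane. Dilute acid at or below room temperature should spare the prenyl group, and the 3,5-dimethoxybenzyl ether is not acid-labile because meta-methoxy groups do not stabilise a benzylic cation.

Step 8
Reactants: 11 2-[(3,5-dimethoxybenzyl)oxy]-4,6-dihydroxy-5-prenylbenzaldehyde
Product: 12 2-[(3,5-dimethoxybenzyl)oxy]-4,6-bis(pivaloyloxy)-5-prenylbenzaldehyde
Conditions: PivCl, Et3N, DMAP (cat.), CH2Cl2, 0 → 40 °C
Reagents that add atoms: pivaloyl chloride (PivCl), CC(C)(C)C(=O)Cl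
Why: DMAP-catalysed O-acylation of both phenols; the hydrogen-bonded, doubly flanked phenol reacts more slowly, hence the mild warming.

Step 9
Reactants: 12 2-[(3,5-dimethoxybenzyl)oxy]-4,6-bis(pivaloyloxy)-5-prenylbenzaldehyde; 13 diallyl malonate
Product: 14 diallyl 2-{[2-[(3,5-dimethoxybenzyl)oxy]-4,6-bis(pivaloyloxy)-5-prenylphenyl]methylidene}malonate
Conditions: TiCl4, pyridine, THF, 0 °C → rt
Reagents that add atoms: none
Why: Knoevenagel condensation in its TiCl4/pyridine form, which suits hindered aldehydes and avoids a nucleophilic secondary amine that could attack the aryl pivalates. The two ester groups are identical, so no olefin geometry arises.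

Step 10
Reactants: 14 diallyl 2-{[2-[(3,5-dimethoxybenzyl)oxy]-4,6-bis(pivaloyloxy)-5-prenylphenyl]methylidene}malonate
Product: 16 diallyl (2S)-2-(3,5-dimethoxyphenyl)-5,7-bis(pivaloyloxy)-6-prenylchroman-3,3-dicarboxylate, via oxocarbenium malonate-enolate zwitterion 15 (not isolated)
Conditions: Sc(OTf)3 (10 mol %), Ph-pybox [2,6-bis(4-phenyl-4,5-dihydrooxazol-2-yl)pyridine] (12 mol %; the enantiomer that delivers the (2S) product), 4 Å molecular sieves, ClCH2CH2Cl, 60 °C
Reagents that add atoms: none
Why: Proposed new method: Sc(OTf)3 (trivalent scandium) held by the tridentate pybox ligand chelates the two ester carbonyls of 14 and makes the alkylidene carbon (future C4) a hydride acceptor; one hydrogen of the OCH2Ar group moves to it through a six-membered transition state (1,5-hydride transfer) to give 15, an aryl-substituted oxocarbenium ion with a scandium-bound malonate enolate, which closes by C2–C3 bond formation. The closest known reactions are the Sc(OTf)3-catalysed hydride shift and cyclisation of ortho-benzyloxy benzylidene malonates to racemic 2-arylchroman-3,3-dicarboxylates and the chiral Lewis acid versions on N-benzyl anilines; the enantioselective reaction of a benzyl aryl ether is the untested part. Ring C closes in a 6-endo-trig mode at the oxocarbenium carbon (exo with respect to the enolate double bond). C2 is the only new stereocentre and is under catalyst control: the chiral complex carries the enolate and should let it reach only one face of the planar oxocarbenium ion, which amounts to choosing one of the two enantiotopic benzylic hydrogens because the ion pair should collapse faster than it reorganises. The step needs chemoselectivity in the hydride donor and enantioselectivity in the C–C bond formation. The substrate secures the first: the benzylic CH2 is the only C–H alpha to an ether oxygen within reach of C4, since pivalates have replaced the acetals and the prenyl CH2 sits meta to the acceptor. The acyloxy groups also keep ring A from quenching the electrophilicity of the alkylidene and keep the phenols away from the prenyl group and the acceptor.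

Step 11
Reactants: 16 diallyl (2S)-2-(3,5-dimethoxyphenyl)-5,7-bis(pivaloyloxy)-6-prenylchroman-3,3-dicarboxylate
Product: 18 (2R)-2-(3,5-dimethoxyphenyl)-5,7-bis(pivaloyloxy)-6-prenylchroman-3-carboxylic acid (mixture of C3 epimers), via (2S)-2-(3,5-dimethoxyphenyl)-5,7-bis(pivaloyloxy)-6-prenylchroman-3,3-dicarboxylic acid 17 (not isolated)
Conditions: Pd(PPh3)4 (5 mol %), HCO2H, Et3N, 1,4-dioxane, rt; then 100 °C
Reagents that add atoms: none
Why: Tsuji–Trost deallylation with formate as the hydride source (zerovalent palladium ionises each allyl ester and releases propene), then thermal decarboxylation of the malonic acid. The conditions leave the aryl pivalates and the prenyl group alone and no ester enolate is generated at C3, so C2 should keep its configuration; the C3 epimers converge in step 12.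

Step 12
Reactants: 18 (2R)-2-(3,5-dimethoxyphenyl)-5,7-bis(pivaloyloxy)-6-prenylchroman-3-carboxylic acid
Product: 20 (2R)-2-(3,5-dimethoxyphenyl)-6-prenylchroman-5,7-diyl bis(pivalate), via 2-thioxopyridin-1(2H)-yl (2R)-2-(3,5-dimethoxyphenyl)-5,7-bis(pivaloyloxy)-6-prenylchroman-3-carboxylate 19 (not isolated)
Conditions: 2-mercaptopyridine N-oxide, DCC, DMAP (cat.), CH2Cl2, rt, dark; then t-BuSH, hν (tungsten lamp), rt
Reagents that add atoms: none
Why: Barton reductive decarboxylation: the thiohydroxamate ester fragments in a radical chain to CO2 and the secondary C3 radical, which takes hydrogen from the thiol. C2 is not involved, and fast hydrogen transfer from the thiol should outrun fragmentation of the C2–O1 bond.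

Step 13
Reactants: 20 (2R)-2-(3,5-dimethoxyphenyl)-6-prenylchroman-5,7-diyl bis(pivalate)
Product: 21 (2R)-2-(3,5-dimethoxyphenyl)-6-prenylchroman-5,7-diol
Conditions: DIBAL-H, CH2Cl2, −78 → 0 °C; Rochelle salt work-up
Reagents that add atoms: none
Why: Reductive cleavage of the two aryl pivalates by hydride, which reaches the doubly flanked C5 ester where methanolysis would be slow. Nothing else in 20 is reducible and the non-basic work-up protects the free phloroglucinol ring; C2 carries no acidifying group and is not affected.

## Compound list

1 | phloroglucinol (benzene-1,3,5-triol) | Oc1cc(O)cc(O)c1 | starting material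
2 | 3,5-bis(methoxymethoxy)phenol | COCOc1cc(O)cc(OCOC)c1 | intermediate
3 | [3,5-bis(methoxymethoxy)phenoxy]triisopropylsilane | COCOc1cc(O[Si](C(C)C)(C(C)C)C(C)C)cc(OCOC)c1 | intermediate
4 | prenyl bromide (1-bromo-3-methylbut-2-ene) | CC(C)=CCBr | starting material
5 | [2,6-bis(methoxymethoxy)-4-(triisopropylsilyloxy)phenyl]lithium | [Li]c1c(OCOC)cc(O[Si](C(C)C)(C(C)C)C(C)C)cc1OCOC | intermediate
6 | [3,5-bis(methoxymethoxy)-4-prenylphenoxy]triisopropylsilane | COCOc1cc(O[Si](C(C)C)(C(C)C)C(C)C)cc(OCOC)c1CC=C(C)C | intermediate
7 | 3,5-bis(methoxymethoxy)-4-prenylphenol | COCOc1cc(O)cc(OCOC)c1CC=C(C)C | intermediate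
8 | 2-hydroxy-4,6-bis(methoxymethoxy)-5-prenylbenzaldehyde | O=Cc1c(O)cc(OCOC)c(CC=C(C)C)c1OCOC | intermediate
9 | 3,5-dimethoxybenzyl bromide | COc1cc(CBr)cc(OC)c1 | starting material
10 | 2-[(3,5-dimethoxybenzyl)oxy]-4,6-bis(methoxymethoxy)-5-prenylbenzaldehyde | O=Cc1c(OCc2cc(OC)cc(OC)c2)cc(OCOC)c(CC=C(C)C)c1OCOC | intermediate
11 | 2-[(3,5-dimethoxybenzyl)oxy]-4,6-dihydroxy-5-prenylbenzaldehyde | O=Cc1c(OCc2cc(OC)cc(OC)c2)cc(O)c(CC=C(C)C)c1O | intermediate
12 | 2-[(3,5-dimethoxybenzyl)oxy]-4,6-bis(pivaloyloxy)-5-prenylbenzaldehyde | O=Cc1c(OCc2cc(OC)cc(OC)c2)cc(OC(=O)C(C)(C)C)c(CC=C(C)C)c1OC(=O)C(C)(C)C | intermediate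
13 | diallyl malonate | C=CCOC(=O)CC(=O)OCC=C | starting material
14 | diallyl 2-{[2-[(3,5-dimethoxybenzyl)oxy]-4,6-bis(pivaloyloxy)-5-prenylphenyl]methylidene}malonate | COc1cc(OC)cc(COc2cc(OC(=O)C(C)(C)C)c(CC=C(C)C)c(OC(=O)C(C)(C)C)c2C=C(C(=O)OCC=C)C(=O)OCC=C)c1 | intermediate
15 | oxocarbenium malonate-enolate zwitterion (drawn without the scandium complex) | COc1cc(OC)cc(C=[O+]c2cc(OC(=O)C(C)(C)C)c(CC=C(C)C)c(OC(=O)C(C)(C)C)c2CC(C(=O)OCC=C)=C([O-])OCC=C)c1 | intermediate
16 | diallyl (2S)-2-(3,5-dimethoxyphenyl)-5,7-bis(pivaloyloxy)-6-prenylchroman-3,3-dicarboxylate | COc1cc(OC)cc([C@H]2C(Cc3c(cc(OC(=O)C(C)(C)C)c(CC=C(C)C)c3OC(=O)C(C)(C)C)O2)(C(=O)OCC=C)C(=O)OCC=C)c1 | intermediate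
17 | (2S)-2-(3,5-dimethoxyphenyl)-5,7-bis(pivaloyloxy)-6-prenylchroman-3,3-dicarboxylic acid | COc1cc(OC)cc([C@H]2C(Cc3c(cc(OC(=O)C(C)(C)C)c(CC=C(C)C)c3OC(=O)C(C)(C)C)O2)(C(=O)O)C(=O)O)c1 | intermediate
18 | (2R)-2-(3,5-dimethoxyphenyl)-5,7-bis(pivaloyloxy)-6-prenylchroman-3-carboxylic acid (C3 epimers) | COc1cc(OC)cc([C@H]2C(C(=O)O)Cc3c(cc(OC(=O)C(C)(C)C)c(CC=C(C)C)c3OC(=O)C(C)(C)C)O2)c1 | intermediate
19 | 2-thioxopyridin-1(2H)-yl (2R)-2-(3,5-dimethoxyphenyl)-5,7-bis(pivaloyloxy)-6-prenylchroman-3-carboxylate (C3 epimers) | COc1cc(OC)cc([C@H]2C(C(=O)ON4C=CC=CC4=S)Cc3c(cc(OC(=O)C(C)(C)C)c(CC=C(C)C)c3OC(=O)C(C)(C)C)O2)c1 | intermediate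
20 | (2R)-2-(3,5-dimethoxyphenyl)-6-prenylchroman-5,7-diyl bis(pivalate) | COc1cc(OC)cc([C@H]2CCc3c(cc(OC(=O)C(C)(C)C)c(CC=C(C)C)c3OC(=O)C(C)(C)C)O2)c1 | intermediate
21 | (2R)-2-(3,5-dimethoxyphenyl)-6-prenylchroman-5,7-diol | COc1cc(OC)cc([C@H]2CCc3c(cc(O)c(CC=C(C)C)c3O)O2)c1 | target

## Step count and least certain steps

Total step count: 13. Longest linear sequence: 13 steps, from 1 to 21; compounds 4, 9 and 13 enter as purchased reagents.

**Step 10 (key step, proposed new method).**
- Low reactivity: the ligand-bound scandium centre is a weaker Lewis acid than free Sc(OTf)3. The acceptor is flanked by two ortho substituents and the 3,5-dimethoxybenzyl C–H is only a moderate hydride donor, so the hydride transfer may stall.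
- Poor facial selectivity: ring closure could occur through a background pathway on ligand-free scandium or from a loosely bound ion pair.
- Wrong ring closure: the nucleophilic dimethoxyphenyl ring could add to the activated alkylidene in a Friedel–Crafts sense, closing a seven-membered ring.
- Erosion by reversible ring opening of the product under the Lewis acid.
- Fallback (known chemistry, from 8 to 21): Claisen–Schmidt condensation of 8 with commercial 3,5-dimethoxyacetophenone (KOH, EtOH) would give the chalcone (E)-1-(3,5-dimethoxyphenyl)-3-[2-hydroxy-4,6-bis(methoxymethoxy)-5-prenylphenyl]prop-2-en-1-one F1. Hydrogenation of the enone double bond over RhCl(PPh3)3, which leaves the trisubstituted prenyl olefin, would give the ketone 1-(3,5-dimethoxyphenyl)-3-[2-hydroxy-4,6-bis(methoxymethoxy)-5-prenylphenyl]propan-1-one F2. Corey–Bakshi–Shibata reduction with the (R)-methyl oxazaborolidine and BH3·SMe2 would give the (1S)-alcohol (1S)-1-(3,5-dimethoxyphenyl)-3-[2-hydroxy-4,6-bis(methoxymethoxy)-5-prenylphenyl]propan-1-ol F3. Intramolecular Mitsunobu etherification (PPh3, DIAD), with inversion, would give (2R)-2-(3,5-dimethoxyphenyl)-5,7-bis(methoxymethoxy)-6-prenylchroman F4. Removal of the MOM groups as in step 7 returns to the route at 21.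

**Step 11.**
- Erosion of configuration at C2: the enol formed on loss of CO2 has the aryloxy group of C2 in the beta position, and elimination followed by re-addition would scramble C2.
- Incomplete decarboxylation of the hindered diacid.
- Fallback (from 16 to 20): deallylation at room temperature with Pd(PPh3)4 and morpholine would allow isolation of 17. Coupling with N-hydroxyphthalimide (DIC, DMAP) would give bis(1,3-dioxoisoindolin-2-yl) (2S)-2-(3,5-dimethoxyphenyl)-5,7-bis(pivaloyloxy)-6-prenylchroman-3,3-dicarboxylate F5. Two successive radical decarboxylations (NiCl2·6H2O, 4,4'-di-tert-butyl-2,2'-bipyridine, Zn, PhSiH3) would remove both carboxyl groups without any enol at C3 and rejoin the route at 20.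

**Step 12.**
- Fragmentation of the C3 radical: the C2–O1 bond is beta to the radical and its cleavage would open ring C to a styrene and an aryloxyl radical.
- Addition of thiyl radicals to the prenyl olefin.
- Fallback (from 18 to 20): reduction of the acid through its isobutyl mixed anhydride with NaBH4 would give [(2R)-2-(3,5-dimethoxyphenyl)-5,7-bis(pivaloyloxy)-6-prenylchroman-3-yl]methanol F6. Dess–Martin oxidation would give (2R)-2-(3,5-dimethoxyphenyl)-5,7-bis(pivaloyloxy)-6-prenylchroman-3-carbaldehyde F7. Decarbonylation with stoichiometric RhCl(PPh3)3 in hot toluene, a non-radical removal of the last carbon, rejoins the route at 20.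

**Step 7.**
- Acid-induced cyclisation of the prenyl group onto a freed ortho-phenol, giving a 2,2-dimethylchroman.
- Incomplete cleavage of the MOM ether that is flanked on both sides.
- Fallback (acetal-free, from 1 to 12): Vilsmeier–Haack formylation of 1 would give 2,4,6-trihydroxybenzaldehyde F8. C-Prenylation with 4 (DBU, THF) would give 2,4,6-trihydroxy-3-prenylbenzaldehyde F9. Acylation of the non-chelated para-hydroxyl (PivCl, one equivalent) would give 3,5-dihydroxy-4-formyl-2-prenylphenyl pivalate F10. Alkylation of the less hindered ortho-hydroxyl with 9 (K2CO3, DMF) would give 5-[(3,5-dimethoxybenzyl)oxy]-4-formyl-3-hydroxy-2-prenylphenyl pivalate F11. Pivaloylation as in step 8 returns to the route at 12. This road is shorter but depends on C- versus O-prenylation and on discrimination between the two ortho-hydroxyls, which is why it is held in reserve.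

## Further compounds

F1 | step 10 | (E)-1-(3,5-dimethoxyphenyl)-3-[2-hydroxy-4,6-bis(methoxymethoxy)-5-prenylphenyl]prop-2-en-1-one | COc1cc(OC)cc(C(=O)/C=C/c2c(O)cc(OCOC)c(CC=C(C)C)c2OCOC)c1
F2 | step 10 | 1-(3,5-dimethoxyphenyl)-3-[2-hydroxy-4,6-bis(methoxymethoxy)-5-prenylphenyl]propan-1-one | COc1cc(OC)cc(C(=O)CCc2c(O)cc(OCOC)c(CC=C(C)C)c2OCOC)c1
F3 | step 10 | (1S)-1-(3,5-dimethoxyphenyl)-3-[2-hydroxy-4,6-bis(methoxymethoxy)-5-prenylphenyl]propan-1-ol | COc1cc(OC)cc([C@@H](O)CCc2c(O)cc(OCOC)c(CC=C(C)C)c2OCOC)c1
F4 | step 10 | (2R)-2-(3,5-dimethoxyphenyl)-5,7-bis(methoxymethoxy)-6-prenylchroman | COc1cc(OC)cc([C@H]2CCc3c(cc(OCOC)c(CC=C(C)C)c3OCOC)O2)c1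
F5 | step 11 | bis(1,3-dioxoisoindolin-2-yl) (2S)-2-(3,5-dimethoxyphenyl)-5,7-bis(pivaloyloxy)-6-prenylchroman-3,3-dicarboxylate | COc1cc(OC)cc([C@H]2C(Cc3c(cc(OC(=O)C(C)(C)C)c(CC=C(C)C)c3OC(=O)C(C)(C)C)O2)(C(=O)ON4C(=O)c5ccccc5C4=O)C(=O)ON4C(=O)c5ccccc5C4=O)c1
F6 | step 12 | [(2R)-2-(3,5-dimethoxyphenyl)-5,7-bis(pivaloyloxy)-6-prenylchroman-3-yl]methanol (C3 epimers) | COc1cc(OC)cc([C@H]2C(CO)Cc3c(cc(OC(=O)C(C)(C)C)c(CC=C(C)C)c3OC(=O)C(C)(C)C)O2)c1
F7 | step 12 | (2R)-2-(3,5-dimethoxyphenyl)-5,7-bis(pivaloyloxy)-6-prenylchroman-3-carbaldehyde (C3 epimers) | COc1cc(OC)cc([C@H]2C(C=O)Cc3c(cc(OC(=O)C(C)(C)C)c(CC=C(C)C)c3OC(=O)C(C)(C)C)O2)c1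
F8 | step 7 | 2,4,6-trihydroxybenzaldehyde | O=Cc1c(O)cc(O)cc1O
F9 | step 7 | 2,4,6-trihydroxy-3-prenylbenzaldehyde | O=Cc1c(O)cc(O)c(CC=C(C)C)c1O
F10 | step 7 | 3,5-dihydroxy-4-formyl-2-prenylphenyl pivalate | O=Cc1c(O)cc(OC(=O)C(C)(C)C)c(CC=C(C)C)c1O
F11 | step 7 | 5-[(3,5-dimethoxybenzyl)oxy]-4-formyl-3-hydroxy-2-prenylphenyl pivalate | O=Cc1c(OCc2cc(OC)cc(OC)c2)cc(OC(=O)C(C)(C)C)c(CC=C(C)C)c1O
A1 | alternative 1 | (2R)-7-(tert-butyldimethylsilyloxy)-2-(3,5-dimethoxyphenyl)-2,3,4,6,7,8-hexahydrochromen-5-one (C7 epimers) | COc1cc(OC)cc([C@H]2CCC3=C(CC(O[Si](C)(C)C(C)(C)C)CC3=O)O2)c1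
A2 | alternative 1 | 5-(tert-butyldimethylsilyloxy)-2-[(3R)-3-(3,5-dimethoxyphenyl)-3-hydroxypropyl]cyclohexane-1,3-dione | COc1cc(OC)cc([C@H](O)CCC2C(=O)CC(O[Si](C)(C)C(C)(C)C)CC2=O)c1
A3 | alternative 2 | (2R)-2-(3,5-dimethoxyphenyl)-6-prenyl-5-(triisopropylsilyloxy)chroman-7-ol | COc1cc(OC)cc([C@H]2CCc3c(cc(O)c(CC=C(C)C)c3O[Si](C(C)C)(C(C)C)C(C)C)O2)c1
A4 | alternative 2 | (3R)-3-(3,5-dimethoxyphenyl)-2-oxabicyclo[4.2.0]oct-1(6)-en-7-one | COc1cc(OC)cc([C@H]2CCC3=C(CC3=O)O2)c1
A5 | alternative 2 | triisopropyl[(5-methylhex-4-en-1-yn-1-yl)oxy]silane | CC(C)=CCC#CO[Si](C(C)C)(C(C)C)C(C)C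
A6 | alternative 3 | (2R)-2-(3,5-dimethoxyphenyl)-5,7-bis(methoxymethoxy)-6-prenyl-2H-chromene | COc1cc(OC)cc([C@H]2C=Cc3c(cc(OCOC)c(CC=C(C)C)c3OCOC)O2)c1
A7 | alternative 3 | 5-{[(1R)-1-(3,5-dimethoxyphenyl)prop-2-yn-1-yl]oxy}-1,3-bis(methoxymethoxy)-2-prenylbenzene | COc1cc(OC)cc([C@@H](C#C)Oc2cc(OCOC)c(CC=C(C)C)c(OCOC)c2)c1
A8 | alternative 3 | (1S)-1-(3,5-dimethoxyphenyl)prop-2-yn-1-ol | COc1cc(OC)cc([C@@H](O)C#C)c1
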